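**Retrosynthetic overview**
1. Ring names: A is the 4-alkyl-2-aryloxyphenol ring, B the OH-free 1,3-disubstituted ring, C the catechol ring, D the 1,4-disubstituted ring. The last operation is threefold O-demethylation of macrocycle 14.
2. The 19-membered ring (shortest path) is opened between C3 of ring B and the adjacent CH2 of the B–CH2–CH2–C bridge. Both ends are carried as bromides (13) and joined electrophile to electrophile by nickel-catalysed reductive coupling. All four benzene rings are bought, so the macrocycle is the only ring formed (step 8).
3. Enabling feature: C3 of ring B lies meta to the A–O–B oxygen between two C–H positions, so its sp2 C–Br bond is unhindered. The bridge carbon is a primary sp3 C–Br whose 2-arylethyl radical can only undergo a degenerate 1,2-shift of ring C. The two ether oxygens (A–O–B, C–O–D) act as hinges that let the chain ends meet.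
4. Compound 13 comes from a B-alkyl Suzuki–Miyaura union at the A–CH2CH2–D bridge (styrene 4 plus aryl iodide 10, C–I reacting before C–Br). The two diaryl ethers come from Chan–Lam couplings.

Key step: step 8

Assumption: the target has no stereocentre, and the macrocycle is taken as conformationally mobile (no stable planar or axial chirality), so no stereocontrol is needed.

**Step 1**
Reactants: 1 isovanillin (3-hydroxy-4-methoxybenzaldehyde); 2 (3-bromophenyl)boronic acid
Product: 3 3-(3-bromophenoxy)-4-methoxybenzaldehyde
Conditions: Cu(OAc)2 (1 equiv), pyridine (5 equiv), 4 Å MS, CH2Cl2, air, rt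
Reagents that add atoms: none
Why: Chan–Lam oxidative O-arylation of the phenol with the arylboronic acid runs at room temperature, where the C–Br bond and the aldehyde are inert to copper.

**Step 2**
Reactants: 3 3-(3-bromophenoxy)-4-methoxybenzaldehyde
Product: 4 2-(3-bromophenoxy)-1-methoxy-4-vinylbenzene
Conditions: MePPh3Br, KOtBu, THF, 0 °C to rt
Reagents that add atoms: methyltriphenylphosphonium bromide, C[P+](c1ccccc1)(c1ccccc1)c1ccccc1.[Br-]
Why: Wittig methylenation of a non-enolisable aromatic aldehyde is reliable and leaves the aryl bromide and the diaryl ether untouched.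

**Step 3**
Reactants: 5 3-hydroxy-4,5-dimethoxybenzaldehyde; 6 (4-iodophenyl)boronic acid
Product: 7 3-(4-iodophenoxy)-4,5-dimethoxybenzaldehyde
Conditions: Cu(OAc)2 (1 equiv), pyridine (5 equiv), 4 Å MS, CH2Cl2, air, rt
Reagents that add atoms: none
Why: Chan–Lam O-arylation at room temperature should form the C–O–D ether while the C–I bond, needed in step 6, stays intact.

**Step 4**
Reactants: 7 3-(4-iodophenoxy)-4,5-dimethoxybenzaldehyde
Product: 8 1-(4-iodophenoxy)-2,3-dimethoxy-5-vinylbenzene
Conditions: MePPh3Br, KOtBu, THF, 0 °C to rt
Reagents that add atoms: methyltriphenylphosphonium bromide, C[P+](c1ccccc1)(c1ccccc1)c1ccccc1.[Br-]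
Why: Wittig methylenation installs the second bridge carbon on ring C without touching the aryl iodide.

**Step 5**
Reactants: 8 1-(4-iodophenoxy)-2,3-dimethoxy-5-vinylbenzene
Product: 10 2-[3-(4-iodophenoxy)-4,5-dimethoxyphenyl]ethan-1-ol, via fragment CD alkylborane 9 (not isolated)
Conditions: 9-BBN, THF, 0 °C to rt; then NaOH aq, H2O2, 0 °C to rt
Reagents that add atoms: 9-BBN, B1C2CCCC1CCC2 (its boron unit is carried only by 9); hydrogen peroxide, OO
Why: Hydroboration–oxidation with the bulky 9-BBN places boron on the terminal styrene carbon, and alkaline peroxide then gives the primary alcohol with the aryl iodide intact.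

**Step 6**
Reactants: 4 2-(3-bromophenoxy)-1-methoxy-4-vinylbenzene; 10 2-[3-(4-iodophenoxy)-4,5-dimethoxyphenyl]ethan-1-ol
Product: 12 2-[3-(4-{2-[3-(3-bromophenoxy)-4-methoxyphenyl]ethyl}phenoxy)-4,5-dimethoxyphenyl]ethan-1-ol, via fragment AB alkylborane 11 (not isolated)
Conditions: 4, 9-BBN (1.05 equiv), THF, rt; then 10 (1.1 equiv), Pd(dppf)Cl2 (5 mol %), Cs2CO3, DMF/THF/H2O, rt
Reagents that add atoms: 9-BBN, B1C2CCCC1CCC2 (its boron unit is carried only by 11)
Why: In this B-alkyl Suzuki–Miyaura coupling the primary alkylborane transfers to the aryl-palladium species formed from the C–I bond of ring D, which adds to zerovalent palladium at room temperature much faster than the C–Br bond of ring B, and the free hydroxyl is tolerated.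

**Step 7**
Reactants: 12 seco-alcohol
Product: 13 1-(2-bromoethyl)-3-(4-{2-[3-(3-bromophenoxy)-4-methoxyphenyl]ethyl}phenoxy)-4,5-dimethoxybenzene (seco-dibromide)
Conditions: CBr4, PPh3, CH2Cl2, 0 °C
Reagents that add atoms: carbon tetrabromide, BrC(Br)(Br)Br
Why: The Appel reaction converts the primary alcohol into the bromide by SN2 displacement of the oxyphosphonium group under neutral conditions, so elimination to the styrene is avoided.

**Step 8**
Reactants: 13 seco-dibromide
Product: 14 tri-O-methyl ether of the target (macrocycle with OMe on ring A and two OMe on ring C)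
Conditions: NiBr2(dme) (30 mol %), 4,4'-di-tert-butyl-2,2'-bipyridine (dtbbpy, 33 mol %), NaI (25 mol %), Zn dust (4 equiv), DMA, 60 °C; 13 added by syringe pump over 16 h (final 0.01 M)
Reagents that add atoms: none
Why: Proposed new method: zerovalent (dtbbpy)nickel should insert only into the sp2 C–Br bond at C3 of ring B to give a persistent divalent aryl-nickel bromide, a monovalent nickel halide should abstract bromine from the primary sp3 C–Br bond to give the 2-(ring C)ethyl radical, capture of that radical by the aryl-nickel centre on the same chain gives a trivalent aryl(alkyl)nickel species whose reductive elimination forms the ring B–CH2 bond, and zinc returns nickel to the zerovalent state. The closest known reaction type is the intermolecular nickel-catalysed reductive cross-electrophile coupling of aryl bromides with primary alkyl bromides, and nickel-mediated reductive aryl–aryl closure of large cyclophanes is also known, so the new element is the ring-closing aryl–alkyl version on a bis(bibenzyl) chain. The one ring closed is the 19-membered macrocycle (shortest path), formed end to end through a large nickelacycle, so no exo or endo question arises. No stereocentre is formed. Cross-coupling over homo-coupling is secured by the different hybridisation of the two C–Br carbons, which nickel activates by different mechanisms, and ring closure over oligomerisation is secured by slow addition, which keeps free 13 well below the nickel concentration so that each aryl bromide is metalated before its alkyl end is activated, helped by the two ether-oxygen hinges. The base-free medium spares the elimination-prone 2-arylethyl bromide, and the only rearrangement open to the radical, a 1,2-shift of ring C, is degenerate.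

**Step 9**
Reactants: 14 tri-O-methyl macrocycle
Product: 15 target CNP0495401.0
Conditions: BBr3 (excess), CH2Cl2, −78 °C to rt, argon; then H2O
Reagents that add atoms: none
Why: BBr3 ether cleavage removes the three methyl groups by bromide attack at the sp3 carbon, whereas the two diaryl ether C–O bonds offer no such carbon and should survive.

**Compound list**
1 | isovanillin (3-hydroxy-4-methoxybenzaldehyde) | COc1ccc(C=O)cc1O | starting material
2 | (3-bromophenyl)boronic acid | OB(O)c1cccc(Br)c1 | starting material
3 | 3-(3-bromophenoxy)-4-methoxybenzaldehyde | COc1ccc(C=O)cc1Oc1cccc(Br)c1 | intermediate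
4 | 2-(3-bromophenoxy)-1-methoxy-4-vinylbenzene | COc1ccc(C=C)cc1Oc1cccc(Br)c1 | intermediate
5 | 3-hydroxy-4,5-dimethoxybenzaldehyde | COc1cc(C=O)cc(O)c1OC | starting material
6 | (4-iodophenyl)boronic acid | OB(O)c1ccc(I)cc1 | starting material
7 | 3-(4-iodophenoxy)-4,5-dimethoxybenzaldehyde | COc1cc(C=O)cc(Oc2ccc(I)cc2)c1OC | intermediate
8 | 1-(4-iodophenoxy)-2,3-dimethoxy-5-vinylbenzene | COc1cc(C=C)cc(Oc2ccc(I)cc2)c1OC | intermediate
9 | 9-{2-[3-(4-iodophenoxy)-4,5-dimethoxyphenyl]ethyl}-9-borabicyclo[3.3.1]nonane | COc1cc(CCB2C3CCCC2CCC3)cc(Oc2ccc(I)cc2)c1OC | intermediate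
10 | 2-[3-(4-iodophenoxy)-4,5-dimethoxyphenyl]ethan-1-ol | COc1cc(CCO)cc(Oc2ccc(I)cc2)c1OC | intermediate
11 | 9-{2-[3-(3-bromophenoxy)-4-methoxyphenyl]ethyl}-9-borabicyclo[3.3.1]nonane | COc1ccc(CCB2C3CCCC2CCC3)cc1Oc1cccc(Br)c1 | intermediate
12 | 2-[3-(4-{2-[3-(3-bromophenoxy)-4-methoxyphenyl]ethyl}phenoxy)-4,5-dimethoxyphenyl]ethan-1-ol | COc1ccc(CCc2ccc(Oc3cc(CCO)cc(OC)c3OC)cc2)cc1Oc1cccc(Br)c1 | intermediate
13 | 1-(2-bromoethyl)-3-(4-{2-[3-(3-bromophenoxy)-4-methoxyphenyl]ethyl}phenoxy)-4,5-dimethoxybenzene | COc1ccc(CCc2ccc(Oc3cc(CCBr)cc(OC)c3OC)cc2)cc1Oc1cccc(Br)c1 | intermediate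
14 | tri-O-methyl ether of the target macrocycle | COc1ccc2cc1Oc1cccc(c1)CCc1cc(OC)c(OC)c(c1)Oc1ccc(cc1)CC2 | intermediate
15 | CNP0495401.0 | Oc1ccc2cc1Oc1cccc(c1)CCc1cc(O)c(O)c(c1)Oc1ccc(cc1)CC2 | target

**Total step count:** 9
**Longest linear sequence:** 7 (steps 3, 4, 5, 6, 7, 8, 9)

**Steps most likely to fail**

1. Step 8. Reduction of either C–Br terminus to C–H, β-hydride elimination at the alkyl-nickel stage, or coupling between chains may outrun ring closure, because the short-lived alkyl radical must find the nickel centre on its own chain.
   - The fallback sets out from 13 and comes back at 14.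
   - KOtBu in THF at 0 °C should eliminate HBr from the 2-arylethyl bromide and give the seco-styrene F1.
   - Hydroboration with 9-BBN in THF gives the seco-alkylborane F2.
   - F2 is added slowly to Pd(dppf)Cl2, AsPh3 and Cs2CO3 in DMF/THF/H2O at 50 °C under high dilution.
   - This B-alkyl Suzuki–Miyaura macrocyclisation is a well-precedented closure of large rings. It makes the same ring B–CH2 bond by a two-electron nucleophile–electrophile pairing in which both partners are persistent.

2. Step 6. Discrimination between the C–I bond of ring D and the C–Br bond of ring B may be lost, so that the borane also couples at ring B and the chains oligomerise.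
   - The fallback sets out from 1 and 10 and comes back at 12. It attaches ring B only after the palladium step.
   - Wittig methylenation of 1 (MePPh3Br, KOtBu, both in excess for the free phenol) gives 2-methoxy-5-vinylphenol F3.
   - 9-BBN (2.2 equiv) gives the C,O-diborylated intermediate F4, whose O–B bond is cleaved again by the aqueous base.
   - Coupling with 10 under Pd(dppf)Cl2 and Cs2CO3 gives the ring A phenol F5, with no aryl bromide present.
   - Chan–Lam arylation of F5 with 2 (Cu(OAc)2, pyridine, CH2Cl2, air, rt) takes the phenol in preference to the primary alcohol and gives 12.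

3. Step 3. Transfer of the aryl group to copper and C–O bond formation may be slow for the phenol of 5, which is flanked by a methoxy group and deactivated by the aldehyde. Protodeboronation and oxidation of 6 would then consume the boronic acid.
   - The fallback sets out from 5 and comes back at 7.
   - It is an Ullmann-type coupling of 5 with excess 1,4-diiodobenzene (Ic1ccc(I)cc1) using CuI, N,N-dimethylglycine and Cs2CO3 in dioxane at 90 °C.
   - The aryl partner is then an electrophile instead of a boron nucleophile, and no oxidant is needed.
   - No compound outside the list is made (entry F0).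

**Further compounds**
F1 | step 8 | 1-(4-{2-[3-(3-bromophenoxy)-4-methoxyphenyl]ethyl}phenoxy)-2,3-dimethoxy-5-vinylbenzene (seco-styrene) | COc1ccc(CCc2ccc(Oc3cc(C=C)cc(OC)c3OC)cc2)cc1Oc1cccc(Br)c1
F2 | step 8 | B-alkyl-9-BBN derivative of F1 (seco-alkylborane) | COc1ccc(CCc2ccc(Oc3cc(CCB4C5CCCC4CCC5)cc(OC)c3OC)cc2)cc1Oc1cccc(Br)c1
F3 | step 6 | 2-methoxy-5-vinylphenol | COc1ccc(C=C)cc1O
F4 | step 6 | C,O-bis(9-borabicyclo[3.3.1]nonan-9-yl) derivative of F3 | COc1ccc(CCB2C3CCCC2CCC3)cc1OB1C2CCCC1CCC2
F5 | step 6 | 5-(2-{4-[5-(2-hydroxyethyl)-2,3-dimethoxyphenoxy]phenyl}ethyl)-2-methoxyphenol | COc1ccc(CCc2ccc(Oc3cc(CCO)cc(OC)c3OC)cc2)cc1O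
F0 | step 3 | none | none
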